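**Plan**

1. Carotenoid numbering is used, with the hydroxylated half unprimed; the target is all-E (3S,6S,6'S)-ε,ε-caroten-3-ol. The retrosynthesis removes a silyl group from O3, then cuts the sp2–sp2 single bond C10'–C11', then its twin C10–C11.
2. This leaves two terminal enynes (ring–C7=C8–C9≡C10), the two methyl groups C19 and C19' (from Me3Al), and the C11–C11' pentaene as a diiodide made from commercial C10 dialdehyde (C12–C12').
3. Enabling feature: at each chain end a methyl-branched trisubstituted E alkene (C9'(C19')=C10', C9(C19)=C10) sits next to the bond to be made. That array is the syn-methylmetalation product of a terminal alkyne, so Zr-catalysed carboalumination of the enyne makes C9'–C19', fixes C9'=C10' as E and leaves a C10'–Al bond that is cross-coupled in the same flask with the C11' alkenyl iodide.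
4. Forward order: racemic α-ionone → (S)-α-ionone → enyne 5 (serves both ends) → C3 oxidation, reduction, silylation → 8; dialdehyde 9 → diiodide 10; 8 + 10 → iodide 12 (C10–C11); 5 + 12 → 14 (C10'–C11'); desilylation. Both ε rings (C1–C6 and C1'–C6') come in intact from α-ionone; no ring is formed.
5. Stereochemistry: C6 and C6' from resolved (S)-α-ionone; C3 from a reagent-controlled CBS reduction; C7=C8 and C7'=C8' from ionone; C9=C10 and C9'=C10' from syn-carboalumination; C11=C12 and C11'=C12' from Takai olefination; the three central alkenes from the dialdehyde; the Pd couplings retain alkene geometry.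

Key step: step 8

**Step 1**
Reactants: 1 racemic α-ionone, (E)-4-(2,6,6-trimethylcyclohex-2-en-1-yl)but-3-en-2-one
Product: 2 (S)-(−)-α-ionone, (E)-4-[(1S)-2,6,6-trimethylcyclohex-2-en-1-yl]but-3-en-2-one
Conditions: preparative SFC, amylose tris(3,5-dimethylphenylcarbamate) chiral stationary phase, CO2/MeOH; the laevorotatory enantiomer is collected
Reagents that add atoms: none
Why: Resolution by chromatography on a chiral stationary phase, a separation type established for the ionone enantiomers, fixes the (6S) configuration of both end rings at the outset from a cheap racemate without any bond being made.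

**Step 2**
Reactants: 2 (S)-(−)-α-ionone
Product: 5 (6S)-6-[(1E)-but-1-en-3-yn-1-yl]-1,5,5-trimethylcyclohex-1-ene, via lithium dienolate 3 (not isolated), via dienyl diethyl phosphate 4 (not isolated)
Conditions: LiN(i-Pr)2 (1.05 equiv), THF, −78 °C; ClP(O)(OEt)2 (1.1 equiv), −78 °C → rt; then LiN(i-Pr)2 (2.3 equiv), −78 °C → rt; aq NH4Cl
Reagents that add atoms: none
Why: This is the known one-pot methyl ketone to terminal alkyne conversion (kinetic enolisation at the methyl group, O-phosphorylation, then E2 elimination of diethyl phosphate from the 2-phosphoryloxy-1,3-diene), and the hindered C6–H between quaternary C1 and C5 should be removed far more slowly than the methyl and vinyl protons at −78 °C, so C6 should stay intact.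

**Step 3**
Reactants: 5 (6S)-6-[(1E)-but-1-en-3-yn-1-yl]-1,5,5-trimethylcyclohex-1-ene
Product: 6 (4S)-4-[(1E)-but-1-en-3-yn-1-yl]-3,5,5-trimethylcyclohex-2-en-1-one
Conditions: CrO3 (12 equiv), 3,5-dimethylpyrazole (12 equiv), CH2Cl2, −20 °C
Reagents that add atoms: chromium trioxide, O=[Cr](=O)=O
Why: Allylic oxidation of a trisubstituted cyclohexene to the enone by the hexavalent chromium–3,5-dimethylpyrazole complex should take the ring CH2 next to the CH= terminus (C3), the only unhindered secondary allylic position, as in the known oxidation of α-ionone and its ketal to the 3-oxo compounds, and the cold, non-basic medium should spare the enyne and the C6 stereocentre.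

**Step 4**
Reactants: 6 (4S)-4-[(1E)-but-1-en-3-yn-1-yl]-3,5,5-trimethylcyclohex-2-en-1-one
Product: 7 (1S,4S)-4-[(1E)-but-1-en-3-yn-1-yl]-3,5,5-trimethylcyclohex-2-en-1-ol
Conditions: (R)-Me-CBS oxazaborolidine [(R)-1-methyl-3,3-diphenyltetrahydro-1H,3H-pyrrolo[1,2-c][1,3,2]oxazaborole] (0.2 equiv), catecholborane (1.5 equiv), toluene, −78 °C; MeOH quench, aq NaOH wash
Reagents that add atoms: none
Why: Corey–Bakshi–Shibata reduction under reagent control: the (R)-oxazaborolidine should bind the ketone with the alkenyl arm C4=C5 as the large group and deliver hydride to the face that gives the (3S) carbinol, trans to the C6 side chain, while catecholborane at −78 °C should not hydroborate the terminal alkyne.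

**Step 5**
Reactants: 7 (1S,4S)-4-[(1E)-but-1-en-3-yn-1-yl]-3,5,5-trimethylcyclohex-2-en-1-ol
Product: 8 tert-butyl{[(1S,4S)-4-[(1E)-but-1-en-3-yn-1-yl]-3,5,5-trimethylcyclohex-2-en-1-yl]oxy}dimethylsilane
Conditions: TBSCl, imidazole, DMF, rt
Reagents that add atoms: tert-butyldimethylsilyl chloride, CC(C)(C)[Si](C)(C)Cl
Why: Standard silylation of a secondary allylic alcohol masks the hydroxyl against Me3Al in the later carboalumination and does not touch C3 or C6.

**Step 6**
Reactants: 9 (2E,4E,6E)-2,7-dimethylocta-2,4,6-trienedial (C10 dialdehyde)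
Product: 10 (1E,3E,5E,7E,9E)-1,10-diiodo-3,8-dimethyldeca-1,3,5,7,9-pentaene
Conditions: CrCl2 (16 equiv), CHI3 (5 equiv), THF/1,4-dioxane, 0 °C → rt, dark
Reagents that add atoms: iodoform, IC(I)I
Why: Twofold Takai olefination adds one CHI unit to each aldehyde carbon (C12 and C12') through a gem-dichromium species whose anti elimination gives the E alkenyl iodide, a preference that is reliable for α-branched enals.

**Step 7**
Reactants: 8 tert-butyl{[(1S,4S)-4-[(1E)-but-1-en-3-yn-1-yl]-3,5,5-trimethylcyclohex-2-en-1-yl]oxy}dimethylsilane; 10 (1E,3E,5E,7E,9E)-1,10-diiodo-3,8-dimethyldeca-1,3,5,7,9-pentaene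
Product: 12 tert-butyl{[(1S,4S)-4-[(1E,3E,5E,7E,9E,11E,13E)-14-iodo-3,7,12-trimethyltetradeca-1,3,5,7,9,11,13-heptaen-1-yl]-3,5,5-trimethylcyclohex-2-en-1-yl]oxy}dimethylsilane, via silyloxy dienyl dimethylalane 11 (not isolated)
Conditions: 8 (1 equiv), Me3Al (2 equiv), Cp2ZrCl2 (0.25 equiv), (CH2Cl)2, rt; volatiles removed in vacuo; then THF, ZnCl2 (0.5 equiv), 10 (3 equiv), Pd2(dba)3 (2.5 mol %), P(2-furyl)3 (10 mol %), DMF, rt, dark
Reagents that add atoms: trimethylaluminium, C[Al](C)C
Why: The one-pot Zr-catalysed carboalumination/Negishi alkenyl–alkenyl cross-coupling should give alane 11 with the C19 methyl group and the E C9=C10 alkene by syn-methylalumination of the terminal alkyne, then form C10–C11 with retention at one of the two equivalent C–I bonds of 10, whose threefold excess (recoverable) should favour mono-coupling.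

**Step 8**
Reactants: 5 (6S)-6-[(1E)-but-1-en-3-yn-1-yl]-1,5,5-trimethylcyclohex-1-ene; 12 the C26 heptaenyl iodide of step 7
Product: 14 (3S,6S,6'S)-3-(tert-butyldimethylsilyloxy)-ε,ε-carotene, via dienyl dimethylalane 13 (not isolated)
Conditions: 5 (1.3 equiv), Me3Al (2 equiv), Cp2ZrCl2 (0.25 equiv), (CH2Cl)2, rt; volatiles removed in vacuo; then THF, ZnCl2 (0.5 equiv), 12 (1 equiv), Pd2(dba)3 (2.5 mol %), P(2-furyl)3 (10 mol %), DMF, rt, dark, argon
Reagents that add atoms: trimethylaluminium, C[Al](C)C
Why: Under Cp2ZrCl2 catalysis Me3Al should add across the terminal alkyne C9'≡C10' of 5 by a four-centre syn-carbometalation that places the methyl group on the internal carbon C9' and aluminium on C10', so that alane 13 already holds the C19' methyl group and the E geometry of C9'=C10'; after removal of excess Me3Al, oxidative addition of the C11'–I bond of 12 to zerovalent palladium, ZnCl2-assisted transfer of the dienyl group from aluminium to palladium and reductive elimination should forge the C10'–C11' bond with retention at both alkene carbons. The closest known reaction type is the one-pot zirconium-catalysed carboalumination/palladium-catalysed Negishi alkenyl–alkenyl coupling used for retinoids and symmetrical carotenes. No ring is closed and no sp3 stereocentre is created; the stereochemical element made here is the trisubstituted C9'=C10' alkene, controlled by the syn addition, while C6', C6 and C3 are carried through unchanged. The step needs regioselectivity (methyl at C9'), chemoselectivity (alkyne over the ring C4'=C5' alkene and over the polyene of 12) and freedom from acid or base that would move the ε double bonds or epimerise the doubly allylic C6 and C6' hydrogens; the terminal, diene-conjugated alkyne secures the first two, the single C(sp2)–I bond of 12 directs the palladium, and the neutral aprotic medium at room temperature in the dark, with the hydroxyl masked as its TBS ether, secures the rest.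

**Step 9**
Reactants: 14 (3S,6S,6'S)-3-(tert-butyldimethylsilyloxy)-ε,ε-carotene
Product: 15 (3S,6S,6'S)-ε,ε-caroten-3-ol (all-E)
Conditions: Bu4NF (1.5 equiv), THF, 0 °C → rt, dark, argon
Reagents that add atoms: none
Why: Fluoride-induced cleavage of the Si–O bond (silyl ether deprotection) should free the C3 hydroxyl without touching C3–O, the ε-ring alkenes or the polyene.

**Compound list**

1 | racemic α-ionone, (E)-4-(2,6,6-trimethylcyclohex-2-en-1-yl)but-3-en-2-one | CC(=O)/C=C/C1C(C)=CCCC1(C)C | starting material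
2 | (S)-(−)-α-ionone, (E)-4-[(1S)-2,6,6-trimethylcyclohex-2-en-1-yl]but-3-en-2-one | CC1=CCCC(C)(C)[C@@H]1/C=C/C(C)=O | intermediate
3 | lithium (E)-4-[(1S)-2,6,6-trimethylcyclohex-2-en-1-yl]buta-1,3-dien-2-olate | CC1=CCCC(C)(C)[C@@H]1/C=C/C(=C)[O-].[Li+] | intermediate (not isolated)
4 | diethyl (E)-4-[(1S)-2,6,6-trimethylcyclohex-2-en-1-yl]buta-1,3-dien-2-yl phosphate | CC1=CCCC(C)(C)[C@@H]1/C=C/C(=C)OP(=O)(OCC)OCC | intermediate (not isolated)
5 | (6S)-6-[(1E)-but-1-en-3-yn-1-yl]-1,5,5-trimethylcyclohex-1-ene | CC1=CCCC(C)(C)[C@@H]1/C=C/C#C | intermediate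
6 | (4S)-4-[(1E)-but-1-en-3-yn-1-yl]-3,5,5-trimethylcyclohex-2-en-1-one | CC1=CC(=O)CC(C)(C)[C@@H]1/C=C/C#C | intermediate
7 | (1S,4S)-4-[(1E)-but-1-en-3-yn-1-yl]-3,5,5-trimethylcyclohex-2-en-1-ol (hydroxyl trans to the side chain) | C#C/C=C/[C@@H]1C(C)=C[C@@H](O)CC1(C)C | intermediate
8 | tert-butyl{[(1S,4S)-4-[(1E)-but-1-en-3-yn-1-yl]-3,5,5-trimethylcyclohex-2-en-1-yl]oxy}dimethylsilane | C#C/C=C/[C@@H]1C(C)=C[C@@H](O[Si](C)(C)C(C)(C)C)CC1(C)C | intermediate
9 | (2E,4E,6E)-2,7-dimethylocta-2,4,6-trienedial (C10 dialdehyde) | O=C/C(C)=C/C=C/C=C(C)/C=O | starting material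
10 | (1E,3E,5E,7E,9E)-1,10-diiodo-3,8-dimethyldeca-1,3,5,7,9-pentaene | I/C=C/C(C)=C/C=C/C=C(C)/C=C/I | intermediate
11 | {(1E,3E)-4-[(1S,4S)-4-(tert-butyldimethylsilyloxy)-2,6,6-trimethylcyclohex-2-en-1-yl]-2-methylbuta-1,3-dien-1-yl}dimethylalane | C[Al](C)/C=C(C)/C=C/[C@@H]1C(C)=C[C@@H](O[Si](C)(C)C(C)(C)C)CC1(C)C | intermediate (not isolated)
12 | tert-butyl{[(1S,4S)-4-[(1E,3E,5E,7E,9E,11E,13E)-14-iodo-3,7,12-trimethyltetradeca-1,3,5,7,9,11,13-heptaen-1-yl]-3,5,5-trimethylcyclohex-2-en-1-yl]oxy}dimethylsilane | I/C=C/C(C)=C/C=C/C=C(C)/C=C/C=C(C)/C=C/[C@@H]1C(C)=C[C@@H](O[Si](C)(C)C(C)(C)C)CC1(C)C | intermediate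
13 | dimethyl{(1E,3E)-2-methyl-4-[(1S)-2,6,6-trimethylcyclohex-2-en-1-yl]buta-1,3-dien-1-yl}alane | CC1=CCCC(C)(C)[C@@H]1/C=C/C(C)=C/[Al](C)C | intermediate (not isolated)
14 | (3S,6S,6'S)-3-(tert-butyldimethylsilyloxy)-ε,ε-carotene (all-E) | CC1=CCCC(C)(C)[C@@H]1/C=C/C(C)=C/C=C/C(C)=C/C=C/C=C(C)/C=C/C=C(C)/C=C/[C@@H]1C(C)=C[C@@H](O[Si](C)(C)C(C)(C)C)CC1(C)C | intermediate
15 | (3S,6S,6'S)-ε,ε-caroten-3-ol (all-E) | CC1=CCCC(C)(C)[C@@H]1/C=C/C(C)=C/C=C/C(C)=C/C=C/C=C(C)/C=C/C=C(C)/C=C/[C@@H]1C(C)=C[C@@H](O)CC1(C)C | target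

**Step count and risks**

Total step count: 9. Longest linear sequence: 8 steps (steps 1, 2, 3, 4, 5, 7, 8, 9).

Steps most likely to fail:

Step 3. The oxidant may abstract the doubly allylic C6–H or attack the conjugated enyne instead of oxidising C3, and the enone once formed may lose C6 integrity by enolisation. The fallback sets out from compound 2 and comes back at compound 8; it oxidises before the alkyne exists, with the side-chain ketone masked. Compound 2 is converted with ethylene glycol, HC(OMe)3 and catalytic p-TsOH into the ethylene ketal F1. Allylic oxidation of the ketal (t-BuOOH with catalytic CrO3 in CH2Cl2), a reaction type with close precedent on this very ring system, gives the 3-oxo ketal F2. Reduction with the (R)-CBS oxazaborolidine and catecholborane gives the (3S) hydroxy ketal F3, and TBSCl/imidazole gives its silyl ether F4. Pyridinium p-toluenesulfonate in wet acetone releases the silyloxy ketone F5. The alkyne protocol of step 2, through the lithium dienolate F6 and the enol phosphate F7, then gives compound 8.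

Step 4. Facial selectivity may be poor if the preference of the catalyst and the intrinsic bias of the ring (axial methyl group at C1, pseudoaxial side chain at C6) oppose each other. The fallback sets out from compound 6 and comes back at compound 7; it relies on substrate control followed by stereochemical correction. Luche reduction (NaBH4, CeCl3·7H2O, MeOH, −78 °C) should give 7 together with its C3 epimer, the cis alcohol F8, and the two are separated by chromatography. F8 is inverted by Mitsunobu reaction (4-nitrobenzoic acid, PPh3, diisopropyl azodicarboxylate, THF) to the (3S) 4-nitrobenzoate F9, and methanolysis (K2CO3, MeOH) gives compound 7.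

Step 7. The mono-coupled iodide may couple a second time at its remaining C–I bond, and the polyenyl iodides may isomerise or decompose during the separation from excess diiodide. The fallback sets out from compound 9 (with alane 11 made from 8 as in step 7) and comes back at compound 12; it differentiates the two chain termini by oxidation level instead of by stoichiometry. A single Takai olefination on an excess of 9 (3 equiv of 9, CHI3, CrCl2, THF, 0 °C) gives the iodo aldehyde F10, so the statistical event is moved to the cheap commercial dialdehyde. Alane 11 is treated with a full equivalent of ZnCl2, so that an aldehyde-tolerant alkenylzinc chloride is the coupling species, and is joined to F10 with Pd2(dba)3/P(2-furyl)3 to give the silyl-protected apo-aldehyde F11. A second Takai olefination of F11 gives compound 12.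

**Further compounds**

F1 | step 3 | 2-methyl-2-{(E)-2-[(1S)-2,6,6-trimethylcyclohex-2-en-1-yl]ethenyl}-1,3-dioxolane | CC1=CCCC(C)(C)[C@@H]1/C=C/C1(C)OCCO1
F2 | step 3 | (4S)-3,5,5-trimethyl-4-[(E)-2-(2-methyl-1,3-dioxolan-2-yl)ethenyl]cyclohex-2-en-1-one | CC1=CC(=O)CC(C)(C)[C@@H]1/C=C/C1(C)OCCO1
F3 | step 3 | (1S,4S)-3,5,5-trimethyl-4-[(E)-2-(2-methyl-1,3-dioxolan-2-yl)ethenyl]cyclohex-2-en-1-ol | CC1(OCCO1)/C=C/[C@@H]2C(C)=C[C@@H](O)CC2(C)C
F4 | step 3 | tert-butyldimethyl{[(1S,4S)-3,5,5-trimethyl-4-[(E)-2-(2-methyl-1,3-dioxolan-2-yl)ethenyl]cyclohex-2-en-1-yl]oxy}silane | CC1(OCCO1)/C=C/[C@@H]2C(C)=C[C@@H](O[Si](C)(C)C(C)(C)C)CC2(C)C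
F5 | step 3 | (E)-4-[(1S,4S)-4-(tert-butyldimethylsilyloxy)-2,6,6-trimethylcyclohex-2-en-1-yl]but-3-en-2-one | CC(=O)/C=C/[C@@H]1C(C)=C[C@@H](O[Si](C)(C)C(C)(C)C)CC1(C)C
F6 | step 3 | lithium (E)-4-[(1S,4S)-4-(tert-butyldimethylsilyloxy)-2,6,6-trimethylcyclohex-2-en-1-yl]buta-1,3-dien-2-olate | C=C([O-])/C=C/[C@@H]1C(C)=C[C@@H](O[Si](C)(C)C(C)(C)C)CC1(C)C.[Li+]
F7 | step 3 | diethyl (E)-4-[(1S,4S)-4-(tert-butyldimethylsilyloxy)-2,6,6-trimethylcyclohex-2-en-1-yl]buta-1,3-dien-2-yl phosphate | C=C(OP(=O)(OCC)OCC)/C=C/[C@@H]1C(C)=C[C@@H](O[Si](C)(C)C(C)(C)C)CC1(C)C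
F8 | step 4 | (1R,4S)-4-[(1E)-but-1-en-3-yn-1-yl]-3,5,5-trimethylcyclohex-2-en-1-ol | C#C/C=C/[C@@H]1C(C)=C[C@H](O)CC1(C)C
F9 | step 4 | (1S,4S)-4-[(1E)-but-1-en-3-yn-1-yl]-3,5,5-trimethylcyclohex-2-en-1-yl 4-nitrobenzoate | C#C/C=C/[C@@H]1C(C)=C[C@@H](OC(=O)c2ccc(cc2)[N+](=O)[O-])CC1(C)C
F10 | step 7 | (2E,4E,6E,8E)-9-iodo-2,7-dimethylnona-2,4,6,8-tetraenal | I/C=C/C(C)=C/C=C/C=C(C)/C=O
F11 | step 7 | (3S,6S)-3-(tert-butyldimethylsilyloxy)-12'-apo-ε-caroten-12'-al (all-E) | O=C/C(C)=C/C=C/C=C(C)/C=C/C=C(C)/C=C/[C@@H]1C(C)=C[C@@H](O[Si](C)(C)C(C)(C)C)CC1(C)C
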